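**Retrosynthetic overview**

1. Target 21 ⇒ ketol 12 by acidolysis of the tert-butyl and 4-methoxybenzyl groups, acylation of the C8 oxygen with acid 18, and reduction of the C8 ketone anti to a C7 silyloxy group.
2. Feature used: in ring B (C4a, C5, C6, C7, C8, C8a) the C6 ketone is adjacent to C7, a tertiary carbinol carbon bearing CH3, whose other neighbour C8 is a carbonyl in 12. This α-ketol is cut at C6–C7 as a carbene-catalysed crossed benzoin of the C6 aldehyde onto the C7 ketone of a 1,2-dione (11 ⇒ 12).
3. 11 ⇒ enol triflate 8 + CO (C8) + stannane 9 (C7 and its CH3); 8 ⇒ Wittig olefination (acrylate on C3) and Grignard addition of the C5–C6 unit to the pyranone carbonyl (C4a) of kojic acid triflate 2.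
4. Ring order: ring A (C1, O2, C3, C4, C4a, C8a) is the pyran ring of kojic acid and is kept throughout; ring B is the only ring made (step 5, together with the C7 stereocentre); C8 is then set from C7 in step 7.
5. Orsellinic acid 16 enters as its bis(4-methoxybenzyl) ether 18.

Key step: step 5

Remark on numbering: atom labels C1 to C8a in the comments are those of the isochromene skeleton of the target, also for the monocyclic precursors.
Assumption: the exocyclic C4a=C5 bond of the pyranylidene acetaldehydes 5, 7, 8, 10 and 11 is a push–pull bond expected to isomerise easily; each is written as the Z isomer (formyl group syn to the C8a substituent), the geometry consumed in step 5, without implying that this isomer predominates.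
Assumption: which enantiomer of the aminoindanol-derived triazolium salt gives the (7S) ketol 12 cannot be predicted for this substrate; the (5aR,10bS) salt is written and its antipode is used if the first run shows the opposite sense.

**Route**

Step 1
Reactants: 1 kojic acid (5-hydroxy-2-(hydroxymethyl)-4H-pyran-4-one)
Product: 2 6-(hydroxymethyl)-4-oxo-4H-pyran-3-yl trifluoromethanesulfonate
Conditions: PhNTf2, Et3N, DMF, 0 °C to rt
Reagents that add atoms: N-phenylbis(trifluoromethanesulfonimide), O=S(=O)(N(c1ccccc1)S(=O)(=O)C(F)(F)F)C(F)(F)F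
Why: Chemoselective O-triflation: Et3N deprotonates only the acidic enolic 5-OH, whose enolate is sulfonylated by the mild triflyl donor, while the neutral primary alcohol does not react.

Step 2
Reactants: 2 6-(hydroxymethyl)-4-oxo-4H-pyran-3-yl trifluoromethanesulfonate; 3 (1,3-dioxolan-2-ylmethyl)magnesium bromide
Product: 5 (4Z)-6-(hydroxymethyl)-4-(2-oxoethylidene)-4H-pyran-3-yl trifluoromethanesulfonate, via pyranol acetal 4 (not isolated)
Conditions: 3 (3 equiv), CeCl3, THF, −40 to 0 °C; then 2 M HCl, 0 °C to rt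
Reagents that add atoms: (1,3-dioxolan-2-ylmethyl)magnesium bromide (3), Br[Mg]CC1OCCO1; water, O
Why: Organocerium-modified Grignard 1,2-addition to the 4-pyranone carbonyl (the classical route to 4-substituted pyrylium ions; the first equivalent of 3 only deprotonates the CH2OH, and the enol triflate is expected to survive a Grignard reagent in the absence of a nickel or palladium catalyst), after which acid ionises the pyranol, the 4-alkylpyrylium ion loses a side-chain proton and the dioxolane is hydrolysed, the push–pull enal being the thermodynamic sink.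

Step 3
Reactants: 5 (4Z)-6-(hydroxymethyl)-4-(2-oxoethylidene)-4H-pyran-3-yl trifluoromethanesulfonate; 6 tert-butyl (triphenylphosphoranylidene)acetate
Product: 8 tert-butyl (2E)-3-[(4Z)-4-(2-oxoethylidene)-5-(trifluoromethanesulfonyloxy)-4H-pyran-2-yl]prop-2-enoate, via pyran-2-carbaldehyde 7 (not isolated)
Conditions: MnO2 (excess), 6, CH2Cl2, rt
Reagents that add atoms: tert-butyl (triphenylphosphoranylidene)acetate (6), CC(C)(C)OC(=O)C=P(c1ccccc1)(c1ccccc1)c1ccccc1
Why: Tandem MnO2 oxidation–Wittig olefination: the allylic alcohol is oxidised on the MnO2 surface and enal 7 is trapped at once by the stabilised ylide to give the E acrylate, whereas the formyl group at C6, the terminus of the push–pull system, is too deactivated to react with a stabilised ylide.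

Step 4
Reactants: 8 tert-butyl (2E)-3-[(4Z)-4-(2-oxoethylidene)-5-(trifluoromethanesulfonyloxy)-4H-pyran-2-yl]prop-2-enoate; 9 tributyl(1-ethoxyethenyl)stannane
Product: 11 tert-butyl (2E)-3-[(4Z)-4-(2-oxoethylidene)-5-(2-oxopropanoyl)-4H-pyran-2-yl]prop-2-enoate, via ethoxy enone 10 (not isolated)
Conditions: CO (3 atm), 9, Pd(PPh3)4 (cat.), LiCl, THF, 55 °C; then 1 M HCl, rt
Reagents that add atoms: carbon monoxide, [C-]#[O+]; tributyl(1-ethoxyethenyl)stannane (9), CCCC[Sn](CCCC)(CCCC)C(=C)OCC; water, O
Why: Carbonylative Stille coupling: zerovalent palladium inserts into the C8a–OTf bond, CO insertion gives the acylpalladium species (CO becomes C8), the 1-ethoxyethenyl group (C7 and its CH3) is transferred from tin and reductive elimination gives enone 10, whose enol ether is then hydrolysed by dilute acid to the C7 ketone.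

Step 5
Reactants: 11 tert-butyl (2E)-3-[(4Z)-4-(2-oxoethylidene)-5-(2-oxopropanoyl)-4H-pyran-2-yl]prop-2-enoate
Product: 12 tert-butyl (2E)-3-[(7S)-7-hydroxy-7-methyl-6,8-dioxo-7,8-dihydro-6H-isochromen-3-yl]prop-2-enoate
Conditions: (5aR,10bS)-2-(pentafluorophenyl)-5a,10b-dihydro-4H,6H-indeno[2,1-b][1,2,4]triazolo[4,3-d][1,4]oxazin-2-ium tetrafluoroborate (15 mol %), Et3N (15 mol %), 4 Å molecular sieves, degassed toluene, rt to 40 °C
Reagents that add atoms: none
Why: Proposed new method: the triazolylidene released by Et3N adds to the C6 formyl group, proton transfer gives the nucleophilic enaminol (acyl anion equivalent), this attacks the C7 ketone and the carbene is then expelled from the new C6 ketone; the closest known reaction is the enantioselective intramolecular crossed aldehyde–ketone benzoin of keto aldehydes with aminoindanol-derived triazolium salts, which has not been shown for a formyl group that terminates a pyranylidene (doubly vinylogous formate) system. Ring B (C4a, C5, C6, C7, C8, C8a) closes 6-exo-trig. The only new stereocentre, C7, is set by the catalyst: the fused indane blocks one face of the enaminol so that one enantioface of the C7 carbonyl is presented, with hydrogen bonding of the enaminol OH to the C7 oxygen expected to organise the transition state. The step needs the acyl anion pathway to win over protonation at the β carbon, which is disfavoured because C4a is fully substituted and part of the pyran ring; it needs attack at C7 and not C8, secured because C7 is the more electrophilic ketone of the 1,2-dione while C8 is a vinylogous ester carbonyl and would give a five-membered ring; and it needs the formyl group beside the dione arm, which rotation about the push–pull C4a=C5 bond provides. The low electrophilicity of the formyl group is met with the electron-poor, reversibly adding N-pentafluorophenyl carbene and a weak amine base that leaves the acetyl group un-enolised.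

Step 6
Reactants: 12 tert-butyl (2E)-3-[(7S)-7-hydroxy-7-methyl-6,8-dioxo-7,8-dihydro-6H-isochromen-3-yl]prop-2-enoate
Product: 13 tert-butyl (2E)-3-[(7S)-7-methyl-6,8-dioxo-7-(trimethylsilyloxy)-7,8-dihydro-6H-isochromen-3-yl]prop-2-enoate
Conditions: TMSOTf, 2,6-lutidine, CH2Cl2, −78 °C
Reagents that add atoms: trimethylsilyl trifluoromethanesulfonate, C[Si](C)(C)OS(=O)(=O)C(F)(F)F
Why: Silyl ether formation with a silyl triflate and a hindered, non-nucleophilic base, the standard way to cap a hindered tertiary alcohol; the ether rules out hydroxyl-directed hydride delivery and α-ketol rearrangement in step 7, and C7 is not touched.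

Step 7
Reactants: 13 tert-butyl (2E)-3-[(7S)-7-methyl-6,8-dioxo-7-(trimethylsilyloxy)-7,8-dihydro-6H-isochromen-3-yl]prop-2-enoate
Product: 15 tert-butyl (2E)-3-[(7R,8R)-7,8-dihydroxy-7-methyl-6-oxo-7,8-dihydro-6H-isochromen-3-yl]prop-2-enoate, via silyl ether alcohol 14 (not isolated)
Conditions: NaBH4, CeCl3·7H2O, MeOH/THF, −78 °C; then aq. citric acid, 0 °C to rt
Reagents that add atoms: none
Why: Luche 1,2-reduction: C8, a cross-conjugated enone carbonyl, is expected to react before C6, the carbonyl terminus of the pyranylidene push–pull system (pyrylium enolate character), CeCl3 suppresses hydride addition at C1, and with chelation excluded the hydride should enter anti to the C7–OSiMe3 bond (polar 1,2-induction), which sets C8 with its oxygen cis to the C7 oxygen; citric acid then cleaves the trimethylsilyl ether.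

Step 8
Reactants: 16 orsellinic acid (2,4-dihydroxy-6-methylbenzoic acid)
Product: 17 4-methoxybenzyl 2,4-bis[(4-methoxybenzyl)oxy]-6-methylbenzoate
Conditions: 4-methoxybenzyl chloride, K2CO3, Bu4NI (cat.), DMF, 60 °C
Reagents that add atoms: 4-methoxybenzyl chloride, COc1ccc(CCl)cc1
Why: Williamson alkylation of the carboxylate and both phenoxides (the hydrogen-bonded 2-OH needs the warm DMF conditions) gives the fully 4-methoxybenzyl-protected orsellinate.

Step 9
Reactants: 17 4-methoxybenzyl 2,4-bis[(4-methoxybenzyl)oxy]-6-methylbenzoate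
Product: 18 2,4-bis[(4-methoxybenzyl)oxy]-6-methylbenzoic acid
Conditions: KOH, DMSO/H2O, 80 °C; then 1 M HCl, 0 °C, to pH 3
Reagents that add atoms: potassium hydroxide, [K+].[OH-]
Why: Saponification of the hindered 2,6-disubstituted benzoate under forcing hydroxide conditions, to which the aryl 4-methoxybenzyl ethers are inert, followed by cold acidification.

Step 10
Reactants: 15 tert-butyl (2E)-3-[(7R,8R)-7,8-dihydroxy-7-methyl-6-oxo-7,8-dihydro-6H-isochromen-3-yl]prop-2-enoate; 18 2,4-bis[(4-methoxybenzyl)oxy]-6-methylbenzoic acid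
Product: 20 (7R,8R)-3-[(1E)-3-tert-butoxy-3-oxoprop-1-en-1-yl]-7-hydroxy-7-methyl-6-oxo-7,8-dihydro-6H-isochromen-8-yl 2,4-bis[(4-methoxybenzyl)oxy]-6-methylbenzoate, via acid chloride 19 (not isolated)
Conditions: 18, 1-chloro-N,N,2-trimethylprop-1-en-1-amine, CH2Cl2, 0 °C to rt; then 15, Et3N, DMAP, CH2Cl2, 0 °C to rt
Reagents that add atoms: 2,4-bis[(4-methoxybenzyl)oxy]-6-methylbenzoic acid (18), Cc1cc(OCc2ccc(OC)cc2)cc(OCc2ccc(OC)cc2)c1C(=O)O
Why: Acylation through the acid chloride, made under neutral conditions with the chloroenamine so that the 4-methoxybenzyl ethers survive, with DMAP catalysis (nucleophilic acyl substitution): the secondary C8 hydroxyl reacts and the tertiary C7 hydroxyl does not, and no bond to C8 is broken, so both stereocentres are retained.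

Step 11
Reactants: 20 (7R,8R)-3-[(1E)-3-tert-butoxy-3-oxoprop-1-en-1-yl]-7-hydroxy-7-methyl-6-oxo-7,8-dihydro-6H-isochromen-8-yl 2,4-bis[(4-methoxybenzyl)oxy]-6-methylbenzoate
Product: 21 (2E)-3-[(7R,8R)-8-(2,4-dihydroxy-6-methylbenzoyloxy)-7-hydroxy-7-methyl-6-oxo-7,8-dihydro-6H-isochromen-3-yl]prop-2-enoic acid
Conditions: TFA, pentamethylbenzene, CH2Cl2, 0 °C to rt
Reagents that add atoms: none
Why: Acidolysis: TFA cleaves the tert-butyl ester (loss of isobutene) and both aryl 4-methoxybenzyl ethers (benzyl cations captured by pentamethylbenzene), while protonation of the chromophore at the C6 oxygen to a pyrylium ion is expected to protect the C8–O ester bond from ionisation, so C7 and C8 are untouched.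

**Compound list**

1 | kojic acid, 5-hydroxy-2-(hydroxymethyl)-4H-pyran-4-one | OCC1=CC(=O)C(O)=CO1 | starting material
2 | 6-(hydroxymethyl)-4-oxo-4H-pyran-3-yl trifluoromethanesulfonate | OCC1=CC(=O)C(OS(=O)(=O)C(F)(F)F)=CO1 | intermediate
3 | (1,3-dioxolan-2-ylmethyl)magnesium bromide | Br[Mg]CC1OCCO1 | starting material
4 | 4-(1,3-dioxolan-2-ylmethyl)-4-hydroxy-6-(hydroxymethyl)-4H-pyran-3-yl trifluoromethanesulfonate (racemic, formed as its magnesium alkoxide) | OCC1=CC(O)(CC2OCCO2)C(OS(=O)(=O)C(F)(F)F)=CO1 | intermediate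
5 | (4Z)-6-(hydroxymethyl)-4-(2-oxoethylidene)-4H-pyran-3-yl trifluoromethanesulfonate | OCC1=CC(=C/C=O)/C(OS(=O)(=O)C(F)(F)F)=CO1 | intermediate
6 | tert-butyl (triphenylphosphoranylidene)acetate | CC(C)(C)OC(=O)C=P(c1ccccc1)(c1ccccc1)c1ccccc1 | starting material
7 | (4Z)-6-formyl-4-(2-oxoethylidene)-4H-pyran-3-yl trifluoromethanesulfonate | O=CC1=CC(=C/C=O)/C(OS(=O)(=O)C(F)(F)F)=CO1 | intermediate
8 | tert-butyl (2E)-3-[(4Z)-4-(2-oxoethylidene)-5-(trifluoromethanesulfonyloxy)-4H-pyran-2-yl]prop-2-enoate | CC(C)(C)OC(=O)/C=C/C1=CC(=C/C=O)/C(OS(=O)(=O)C(F)(F)F)=CO1 | intermediate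
9 | tributyl(1-ethoxyethenyl)stannane | CCCC[Sn](CCCC)(CCCC)C(=C)OCC | starting material
10 | tert-butyl (2E)-3-[(4Z)-5-(2-ethoxyprop-2-enoyl)-4-(2-oxoethylidene)-4H-pyran-2-yl]prop-2-enoate | CC(C)(C)OC(=O)/C=C/C1=CC(=C/C=O)/C(C(=O)C(=C)OCC)=CO1 | intermediate
11 | tert-butyl (2E)-3-[(4Z)-4-(2-oxoethylidene)-5-(2-oxopropanoyl)-4H-pyran-2-yl]prop-2-enoate | CC(C)(C)OC(=O)/C=C/C1=CC(=C/C=O)/C(C(=O)C(C)=O)=CO1 | intermediate
12 | tert-butyl (2E)-3-[(7S)-7-hydroxy-7-methyl-6,8-dioxo-7,8-dihydro-6H-isochromen-3-yl]prop-2-enoate | O=C1C2=COC(/C=C/C(=O)OC(C)(C)C)=CC2=CC(=O)[C@]1(C)O | intermediate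
13 | tert-butyl (2E)-3-[(7S)-7-methyl-6,8-dioxo-7-(trimethylsilyloxy)-7,8-dihydro-6H-isochromen-3-yl]prop-2-enoate | O=C1C2=COC(/C=C/C(=O)OC(C)(C)C)=CC2=CC(=O)[C@]1(C)O[Si](C)(C)C | intermediate
14 | tert-butyl (2E)-3-[(7R,8R)-8-hydroxy-7-methyl-6-oxo-7-(trimethylsilyloxy)-7,8-dihydro-6H-isochromen-3-yl]prop-2-enoate | O[C@@H]1C2=COC(/C=C/C(=O)OC(C)(C)C)=CC2=CC(=O)[C@]1(C)O[Si](C)(C)C | intermediate
15 | tert-butyl (2E)-3-[(7R,8R)-7,8-dihydroxy-7-methyl-6-oxo-7,8-dihydro-6H-isochromen-3-yl]prop-2-enoate | O[C@@H]1C2=COC(/C=C/C(=O)OC(C)(C)C)=CC2=CC(=O)[C@]1(C)O | intermediate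
16 | orsellinic acid, 2,4-dihydroxy-6-methylbenzoic acid | Cc1cc(O)cc(O)c1C(=O)O | starting material
17 | 4-methoxybenzyl 2,4-bis[(4-methoxybenzyl)oxy]-6-methylbenzoate | Cc1cc(OCc2ccc(OC)cc2)cc(OCc2ccc(OC)cc2)c1C(=O)OCc1ccc(OC)cc1 | intermediate
18 | 2,4-bis[(4-methoxybenzyl)oxy]-6-methylbenzoic acid | Cc1cc(OCc2ccc(OC)cc2)cc(OCc2ccc(OC)cc2)c1C(=O)O | intermediate
19 | 2,4-bis[(4-methoxybenzyl)oxy]-6-methylbenzoyl chloride | Cc1cc(OCc2ccc(OC)cc2)cc(OCc2ccc(OC)cc2)c1C(Cl)=O | intermediate
20 | (7R,8R)-3-[(1E)-3-tert-butoxy-3-oxoprop-1-en-1-yl]-7-hydroxy-7-methyl-6-oxo-7,8-dihydro-6H-isochromen-8-yl 2,4-bis[(4-methoxybenzyl)oxy]-6-methylbenzoate | Cc1cc(OCc2ccc(OC)cc2)cc(OCc2ccc(OC)cc2)c1C(=O)O[C@@H]1C2=COC(/C=C/C(=O)OC(C)(C)C)=CC2=CC(=O)[C@]1(C)O | intermediate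
21 | (2E)-3-[(7R,8R)-8-(2,4-dihydroxy-6-methylbenzoyloxy)-7-hydroxy-7-methyl-6-oxo-7,8-dihydro-6H-isochromen-3-yl]prop-2-enoic acid | Cc1cc(O)cc(O)c1C(=O)O[C@@H]1C2=COC(/C=C/C(=O)O)=CC2=CC(=O)[C@]1(C)O | target

**Step count and risks**

Total step count: 11. Longest linear sequence: 9 steps (steps 1 to 7, 10 and 11, from kojic acid).

Steps most likely to fail:

1. Step 5 (proposed new method). The carbene may fail to engage the deactivated formyl group productively. The enaminol may be protonated at C4a and diverted to an acyl azolium, the carbene may be held up by reversible addition at C1 or at the 1,2-dione, or enantioface discrimination at C7 may be poor. The fallback uses known chemistry and forms C6–C7 with normal polarity, then oxidises C7. It sets out from 8: a carbonylative Stille coupling with Et4Sn in place of 9 (CO, Pd(PPh3)4, LiCl) would give the ethyl ketone tert-butyl (2E)-3-[(4Z)-4-(2-oxoethylidene)-5-propanoyl-4H-pyran-2-yl]prop-2-enoate F1. LiN(SiMe3)2 at −78 °C would close ring B by intramolecular aldol addition of the C7 enolate to the C6 aldehyde, giving tert-butyl (2E)-3-(6-hydroxy-7-methyl-8-oxo-7,8-dihydro-6H-isochromen-3-yl)prop-2-enoate F2 as a diastereomer mixture. Oxidation of the secondary alcohol with the periodinane DMP would give the enolised 1,3-dione tert-butyl (2E)-3-(6-hydroxy-7-methyl-8-oxo-8H-isochromen-3-yl)prop-2-enoate F3. Hydroxylation of its potassium enolate (KN(SiMe3)2) at C7 with an enantiopure (camphorsulfonyl)oxaziridine, the reagent antipode being chosen to give 7S, comes back to the route at 12.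

2. Step 7. The hydride may enter syn to the silyloxy group and give the trans diol, or be delivered to C6 or C1 instead of C8. The fallback sets out from 12 and makes the trans relationship on purpose: hydroxyl-directed reduction with Me4NBH(OAc)3 in MeCN/AcOH delivers hydride to C8 from the face of the C7 oxygen and should give tert-butyl (2E)-3-[(7R,8S)-7,8-dihydroxy-7-methyl-6-oxo-7,8-dihydro-6H-isochromen-3-yl]prop-2-enoate F4. Mitsunobu esterification of its secondary hydroxyl with acid 18 (PPh3, diisopropyl azodicarboxylate) inverts C8 and comes back to the route at 20, so steps 6, 7 and 10 are replaced.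

3. Step 4. Transmetalation may outrun CO insertion (direct vinylation, giving the acetyl compound after hydrolysis), or the push–pull aldehyde may not survive the palladium and acid treatment. The fallback sets out from 8 and brings in the three carbons as an alkyne: Sonogashira coupling with propyne (Pd(PPh3)2Cl2, CuI, Et3N) would give tert-butyl (2E)-3-[(4Z)-4-(2-oxoethylidene)-5-(prop-1-yn-1-yl)-4H-pyran-2-yl]prop-2-enoate F5. Oxidation of the alkyne to the 1,2-dione (PdBr2, CuBr2, O2, aqueous dioxane) comes back to the route at 11.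

**Further compounds**

F1 | step 5 | tert-butyl (2E)-3-[(4Z)-4-(2-oxoethylidene)-5-propanoyl-4H-pyran-2-yl]prop-2-enoate | CC(C)(C)OC(=O)/C=C/C1=CC(=C/C=O)/C(C(=O)CC)=CO1
F2 | step 5 | tert-butyl (2E)-3-(6-hydroxy-7-methyl-8-oxo-7,8-dihydro-6H-isochromen-3-yl)prop-2-enoate (diastereomer mixture) | CC(C)(C)OC(=O)/C=C/C1=CC2=CC(O)C(C)C(=O)C2=CO1
F3 | step 5 | tert-butyl (2E)-3-(6-hydroxy-7-methyl-8-oxo-8H-isochromen-3-yl)prop-2-enoate | CC(C)(C)OC(=O)/C=C/C1=CC2=CC(O)=C(C)C(=O)C2=CO1
F4 | step 7 | tert-butyl (2E)-3-[(7R,8S)-7,8-dihydroxy-7-methyl-6-oxo-7,8-dihydro-6H-isochromen-3-yl]prop-2-enoate | O[C@H]1C2=COC(/C=C/C(=O)OC(C)(C)C)=CC2=CC(=O)[C@]1(C)O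
F5 | step 4 | tert-butyl (2E)-3-[(4Z)-4-(2-oxoethylidene)-5-(prop-1-yn-1-yl)-4H-pyran-2-yl]prop-2-enoate | CC(C)(C)OC(=O)/C=C/C1=CC(=C/C=O)/C(C#CC)=CO1
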